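## Retrosynthetic overview

1. Target 28 ⇐ 27 ⇐ 26: the C8 ester and C14 acetate go on last; the 1β,10α-epoxide comes from OH-directed epoxidation of allylic alcohol 24, the exocyclic methylene from Eschenmoser methylenation, and C14 from Stille hydroxymethylation of enol triflate 20.
2. Ten-membered ring ⇐ six-membered ring: anionic oxy-Cope of the trans-1-vinyl-2-isopropenylcyclohexanol 18, with the regiodefined enolate trapped as 20 (sets the 4E alkene and the C1=C10 geometry).
3. 18 ⇐ enone 12: C5 isopropenyl by α-iodination/Suzuki, C6–O by conjugate borylation/oxidation, vinyl addition to C10=O, trans-lactonisation.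
4. 12 ⇐ epoxy ester 9 (allylic oxidation, reductive epoxide opening) ⇐ bromolactone 7; key step: catalyst-controlled bromolactonisation that breaks the mirror symmetry of dienyl acid 6 and sets the stereocentres from which all others are relayed.
5. 6 ⇐ benzene (Birch reduction, dienyl anion + oxirane, oxidation). Ring order: six-membered carbocycle from benzene → cis-lactone (transient) → trans-fused γ-lactone → ten-membered carbocycle → epoxide.

Labels: germacrane numbers are used throughout. The benzene carbons become C5–C10; C11/C12 come from oxirane, C13 from the Mannich reagent, C1/C2 from the vinyl group, C3/C4/C15 from the isopropenyl group, C14 from the stannane. For the ten-membered compounds α/β have the usual germacranolide meaning (H-7 is α). TBS = tert-butyldimethylsilyl.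

Assumption: (DHQD)2PHAL is taken to give the enantiomer of 7 that is drawn; if the sense of induction is opposite, the pseudo-enantiomer (DHQ)2PHAL is used.

## Route

Step 1
Reactants: 1 benzene
Product: 2 cyclohexa-1,4-diene
Conditions: Li, NH3 (l), EtOH, Et2O, −78 → −33 °C
Reagents that add atoms: none
Why: Birch reduction: stepwise electron transfer from Li and protonation by EtOH stop at the non-conjugated 1,4-diene, which has no stereocentre.

Step 2
Reactants: 2 cyclohexa-1,4-diene
Product: 4 2-(cyclohexa-2,5-dien-1-yl)ethanol, via cyclohexa-2,5-dien-1-yllithium 3 (not isolated)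
Conditions: s-BuLi, TMEDA, THF, −78 °C; then oxirane, −78 → 0 °C
Reagents that add atoms: oxirane C1CO1
Why: Deprotonation of the doubly allylic CH2 gives the pentadienyl-type anion 3, which opens oxirane (SN2) through its central carbon, so the skipped 1,4-diene is kept and the new carbon (C7) sits on the mirror plane of an achiral diene.

Step 3
Reactants: 4 2-(cyclohexa-2,5-dien-1-yl)ethanol
Product: 6 2-(cyclohexa-2,5-dien-1-yl)acetic acid, via 2-(cyclohexa-2,5-dien-1-yl)acetaldehyde 5 (not isolated)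
Conditions: Dess–Martin periodinane, CH2Cl2, 0 °C; then t-BuOH/H2O, 2-methyl-2-butene, NaH2PO4, NaClO2, 0 → 23 °C
Reagents that add atoms: sodium chlorite [Na+].[O-]Cl=O
Why: Dess–Martin oxidation followed in the same flask by Pinnick oxidation takes the primary alcohol to the acid under neutral to weakly acidic conditions that neither isomerise nor aromatise the skipped diene.

Step 4
Reactants: 6 2-(cyclohexa-2,5-dien-1-yl)acetic acid
Product: 7 (3aS,7S,7aS)-7-bromo-3a,6,7,7a-tetrahydro-1-benzofuran-2(3H)-one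
Conditions: NBS (1.1 equiv), (DHQD)2PHAL [hydroquinidine 1,4-phthalazinediyl diether] (10 mol %), CHCl3/hexane 1:1, −40 °C
Reagents that add atoms: N-bromosuccinimide O=C1CCC(=O)N1Br
Why: Key step, catalytic enantioselective bromolactonization (desymmetrization): the alkaloid catalyst binds the carboxylate and NBS and selects one of the two enantiotopic alkenes, and 5-exo anti addition gives the cis-fused lactone, setting C7, C8 (O cis to the side chain) and C9 (Br trans to O) in one operation.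

Step 5
Reactants: 7 (3aS,7S,7aS)-7-bromo-3a,6,7,7a-tetrahydro-1-benzofuran-2(3H)-one
Product: 9 methyl 2-[(1S,2S,6R)-7-oxabicyclo[4.1.0]hept-3-en-2-yl]acetate, via bromohydrin ester 8 (not isolated)
Conditions: K2CO3, MeOH, 0 → 23 °C
Reagents that add atoms: methanol CO
Why: Methanolysis of the lactone frees the C8 alkoxide, which displaces the anti bromide at C9 (intramolecular Williamson SN2, inversion at C9, retention at C8) to give the epoxide cis to the side chain.

Step 6
Reactants: 9 methyl 2-[(1S,2S,6R)-7-oxabicyclo[4.1.0]hept-3-en-2-yl]acetate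
Product: 10 methyl 2-[(1S,2S,6S)-5-oxo-7-oxabicyclo[4.1.0]hept-3-en-2-yl]acetate
Conditions: Rh2(cap)4 (1 mol %, cap = caprolactamate), t-BuOOH (5 equiv), K2CO3 (cat.), CH2Cl2, 23 °C
Reagents that add atoms: tert-butyl hydroperoxide CC(C)(C)OO
Why: Allylic C–H oxidation: the tert-butylperoxyl radical abstracts H from C10, the only allylic CH2, and the allylic peroxide formed at this less hindered terminus collapses to the enone without touching a stereocentre.

Step 7
Reactants: 10 methyl 2-[(1S,2S,6S)-5-oxo-7-oxabicyclo[4.1.0]hept-3-en-2-yl]acetate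
Product: 11 methyl 2-[(1S,6R)-6-hydroxy-4-oxocyclohex-2-en-1-yl]acetate
Conditions: SmI2 (2.2 equiv), THF/MeOH, −90 °C
Reagents that add atoms: none
Why: SmI2 reduction of an α,β-epoxy ketone: the ketyl ejects the Cα–O bond (C9–O) and the samarium enolate is protonated at C9, so the C8–O bond and its configuration are kept.

Step 8
Reactants: 11 methyl 2-[(1S,6R)-6-hydroxy-4-oxocyclohex-2-en-1-yl]acetate
Product: 12 methyl 2-[(1S,6R)-6-(TBSO)-4-oxocyclohex-2-en-1-yl]acetate
Conditions: TBSOTf, 2,6-lutidine, CH2Cl2, −78 °C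
Reagents that add atoms: tert-butyldimethylsilyl trifluoromethanesulfonate CC(C)(C)[Si](C)(C)OS(=O)(=O)C(F)(F)F
Why: Silylation at −78 °C is faster than dehydration or lactonisation of the β-hydroxy ketone and masks C8–OH as a poor leaving group.

Step 9
Reactants: 12 methyl 2-[(1S,6R)-6-(TBSO)-4-oxocyclohex-2-en-1-yl]acetate
Product: 13 methyl 2-[(1S,6R)-6-(TBSO)-3-iodo-4-oxocyclohex-2-en-1-yl]acetate
Conditions: I2, pyridine/CH2Cl2 1:1, 0 → 23 °C
Reagents that add atoms: iodine II
Why: Johnson α-iodination: pyridine adds to C6, the enolate is iodinated at C5 and pyridine is expelled, giving the 2-iodoenone without touching C7 or C8.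

Step 10
Reactants: 13 methyl 2-[(1S,6R)-6-(TBSO)-3-iodo-4-oxocyclohex-2-en-1-yl]acetate
Product: 14 methyl 2-[(1S,6R)-6-(TBSO)-4-oxo-3-(prop-1-en-2-yl)cyclohex-2-en-1-yl]acetate
Conditions: isopropenyl-B(pin), Pd(PhCN)2Cl2 (5 mol %), AsPh3, Ag2O, THF/H2O 8:1, 23 °C
Reagents that add atoms: isopropenylboronic acid pinacol ester CC(=C)B1OC(C)(C)C(C)(C)O1
Why: Suzuki–Miyaura coupling under the mild Ag2O/AsPh3 conditions used for 2-iodoenones joins C5 to the isopropenyl group (C4, C3, C15) without base-induced loss of the β-silyloxy group.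

Step 11
Reactants: 14 methyl 2-[(1S,6R)-6-(TBSO)-4-oxo-3-(prop-1-en-2-yl)cyclohex-2-en-1-yl]acetate
Product: 16 methyl 2-[(1S,2S,3R,6R)-6-(TBSO)-2-hydroxy-4-oxo-3-(prop-1-en-2-yl)cyclohexyl]acetate, via boryl ketone 15 (not isolated)
Conditions: B2pin2, CuCl (5 mol %), NaOt-Bu (10 mol %), DPEphos (5 mol %), MeOH (2 equiv), THF, 23 °C; then H2O2, pH 7 phosphate buffer, 0 °C
Reagents that add atoms: bis(pinacolato)diboron CC1(C)OB(OC1(C)C)B1OC(C)(C)C(C)(C)O1; hydrogen peroxide OO
Why: Copper-catalysed conjugate borylation puts boron on C6 from the face opposite the C7 and C8 substituents, protonation of the enolate at C5 places the isopropenyl group trans to boron (also the more stable epimer), and peroxide oxidation replaces boron by OH with retention, setting C6 and C5.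

Step 12
Reactants: 16 methyl 2-[(1S,2S,3R,6R)-6-(TBSO)-2-hydroxy-4-oxo-3-(prop-1-en-2-yl)cyclohexyl]acetate
Product: 18 (3aS,4R,6R,7R,7aS)-4-(TBSO)-6-ethenyl-6-hydroxy-7-(prop-1-en-2-yl)hexahydro-1-benzofuran-2(3H)-one, via diol ester 17 (not isolated)
Conditions: CH2=CHMgBr (3 equiv), LaCl3·2LiCl, THF, −78 °C; aq. NH4Cl; then pyridinium p-toluenesulfonate (cat.), PhH, 50 °C
Reagents that add atoms: vinylmagnesium bromide C=C[Mg]Br
Why: Grignard 1,2-addition (LaCl3·2LiCl suppresses enolisation) occurs by equatorial attack because the axial face of C10 is blocked by the axial C8–OTBS group, so the vinyl group ends trans to the C5 isopropenyl group, and the pyridinium salt then closes the trans-fused γ-lactone (lactonization) between C6–OH and the ester.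

Step 13
Reactants: 18 (3aS,4R,6R,7R,7aS)-4-(TBSO)-6-ethenyl-6-hydroxy-7-(prop-1-en-2-yl)hexahydro-1-benzofuran-2(3H)-one
Product: 20 8β-(TBSO)-10-(trifluoromethanesulfonyloxy)-13,14-dinorgermacra-1(10),4-dien-6α,12-olide, via potassium enolate 19 (not isolated)
Conditions: KN(SiMe3)2 (1.05 equiv), 18-crown-6, THF, −78 → 23 °C; then PhNTf2, −78 → 0 °C
Reagents that add atoms: N-phenylbis(trifluoromethanesulfonimide) O=S(=O)(N(c1ccccc1)S(=O)(=O)C(F)(F)F)C(F)(F)F
Why: Anionic oxy-Cope rearrangement ([3,3]): the potassium alkoxide of the trans-diequatorial divinyl system reacts through a chair transition state with both ring bonds (C10–C9 and C5–C6) equatorial, which gives the 4E alkene and an enolate with C9 and C2 trans, and O-triflation at −78 °C fixes this enolate before it can equilibrate towards C9 and expel the C8 silyloxy group.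

Step 14
Reactants: 20 8β-(TBSO)-10-(trifluoromethanesulfonyloxy)-13,14-dinorgermacra-1(10),4-dien-6α,12-olide
Product: 21 8β-(TBSO)-14-hydroxy-13-norgermacra-1(10),4-dien-6α,12-olide
Conditions: Bu3SnCH2OH, Pd(PPh3)4 (5 mol %), LiCl, THF, 60 °C
Reagents that add atoms: (tributylstannyl)methanol OC[Sn](CCCC)(CCCC)CCCC
Why: Stille (Migita–Kosugi–Stille) coupling of the enol triflate with the hydroxymethylstannane installs C14 with retention of the C1=C10 geometry, LiCl assisting transmetallation.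

Step 15
Reactants: 21 8β-(TBSO)-14-hydroxy-13-norgermacra-1(10),4-dien-6α,12-olide
Product: 24 8β-(TBSO)-14-hydroxygermacra-1(10),4,11(13)-trien-6α,12-olide, via Mannich base 22 (not isolated), via trimethylammonium iodide 23 (not isolated)
Conditions: LiN(SiMe3)2 (2.3 equiv), THF, −78 °C; CH2=NMe2+ I−, −78 → 23 °C; then MeI, MeOH, 23 °C; then aq. NaHCO3, CH2Cl2, 23 °C
Reagents that add atoms: N,N-dimethylmethyleneiminium iodide C=[N+](C)C.[I-]; iodomethane CI
Why: Eschenmoser methylenation: the lactone enolate undergoes Mannich aminomethylation at C11, N-methylation creates a leaving group and mild base induces elimination to the exocyclic alkene, while C7 is not enolisable and stays fixed.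

Step 16
Reactants: 24 8β-(TBSO)-14-hydroxygermacra-1(10),4,11(13)-trien-6α,12-olide
Product: 26 14-acetoxy-1β,10α-epoxy-8β-(TBSO)germacra-4,11(13)-dien-6α,12-olide, via epoxy alcohol 25 (not isolated)
Conditions: VO(acac)2 (5 mol %), t-BuOOH (1.5 equiv), CH2Cl2, 0 °C; then Ac2O, pyridine, 4-(dimethylamino)pyridine, 0 → 23 °C
Reagents that add atoms: tert-butyl hydroperoxide CC(C)(C)OO; acetic anhydride CC(=O)OC(C)=O
Why: Vanadium-catalysed hydroxyl-directed epoxidation (Sharpless–Michaelson type) delivers oxygen from the C14 alkoxide only to C1=C10 and only to its outer face, because the alkene plane stands perpendicular to the ten-membered ring with C14 on the β face, so syn addition gives the 1β,10α-epoxide (C1 R, C10 S), and acetylation in the same flask caps C14–OH.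

Step 17
Reactants: 26 14-acetoxy-1β,10α-epoxy-8β-(TBSO)germacra-4,11(13)-dien-6α,12-olide
Product: 27 14-acetoxy-1β,10α-epoxy-8β-hydroxygermacra-4,11(13)-dien-6α,12-olide
Conditions: Bu4NF, AcOH (1:1), THF, 0 → 23 °C
Reagents that add atoms: none
Why: Fluoride-mediated desilylation buffered by AcOH removes the TBS group without opening the epoxide, cleaving the acetate or adding to the methylene lactone.

Step 18
Reactants: 27 14-acetoxy-1β,10α-epoxy-8β-hydroxygermacra-4,11(13)-dien-6α,12-olide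
Product: 28 14-acetoxy-1β,10α-epoxy-8β-(methacryloyloxy)germacra-4,11(13)-dien-6α,12-olide
Conditions: methacrylic anhydride, Et3N, 4-(dimethylamino)pyridine (cat.), CH2Cl2, 0 → 23 °C
Reagents that add atoms: methacrylic anhydride CC(=C)C(=O)OC(=O)C(C)=C
Why: Acylation of the C8 alcohol catalysed by 4-(dimethylamino)pyridine gives the methacrylate with retention at C8 and completes the target.

## Compound list

1 | benzene | c1ccccc1 | starting material
2 | cyclohexa-1,4-diene | C1C=CCC=C1 | intermediate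
3 | cyclohexa-2,5-dien-1-yllithium | [Li]C1C=CCC=C1 | intermediate
4 | 2-(cyclohexa-2,5-dien-1-yl)ethanol | OCCC1C=CCC=C1 | intermediate
5 | 2-(cyclohexa-2,5-dien-1-yl)acetaldehyde | O=CCC1C=CCC=C1 | intermediate
6 | 2-(cyclohexa-2,5-dien-1-yl)acetic acid | OC(=O)CC1C=CCC=C1 | intermediate
7 | (3aS,7S,7aS)-7-bromo-3a,6,7,7a-tetrahydro-1-benzofuran-2(3H)-one (cis-fused lactone, Br trans to the lactone O) | C1C=C[C@@H]2CC(=O)O[C@@H]2[C@H]1Br | intermediate
8 | methyl 2-[(1S,5S,6S)-5-bromo-6-hydroxycyclohex-2-en-1-yl]acetate | C1C=C[C@H](CC(=O)OC)[C@H](O)[C@H]1Br | intermediate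
9 | methyl 2-[(1S,2S,6R)-7-oxabicyclo[4.1.0]hept-3-en-2-yl]acetate (epoxide cis to the side chain) | C1C=C[C@H](CC(=O)OC)[C@@H]2O[C@@H]21 | intermediate
10 | methyl 2-[(1S,2S,6S)-5-oxo-7-oxabicyclo[4.1.0]hept-3-en-2-yl]acetate | O=C1C=C[C@H](CC(=O)OC)[C@@H]2O[C@@H]21 | intermediate
11 | methyl 2-[(1S,6R)-6-hydroxy-4-oxocyclohex-2-en-1-yl]acetate (OH cis to the side chain) | O=C1C=C[C@H](CC(=O)OC)[C@H](O)C1 | intermediate
12 | methyl 2-[(1S,6R)-6-(TBSO)-4-oxocyclohex-2-en-1-yl]acetate | O=C1C=C[C@H](CC(=O)OC)[C@H](O[Si](C)(C)C(C)(C)C)C1 | intermediate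
13 | methyl 2-[(1S,6R)-6-(TBSO)-3-iodo-4-oxocyclohex-2-en-1-yl]acetate | O=C1C(I)=C[C@H](CC(=O)OC)[C@H](O[Si](C)(C)C(C)(C)C)C1 | intermediate
14 | methyl 2-[(1S,6R)-6-(TBSO)-4-oxo-3-(prop-1-en-2-yl)cyclohex-2-en-1-yl]acetate | O=C1C(C(C)=C)=C[C@H](CC(=O)OC)[C@H](O[Si](C)(C)C(C)(C)C)C1 | intermediate
15 | methyl 2-[(1S,2S,3S,6R)-6-(TBSO)-4-oxo-3-(prop-1-en-2-yl)-2-(4,4,5,5-tetramethyl-1,3,2-dioxaborolan-2-yl)cyclohexyl]acetate | O=C1[C@H](C(C)=C)[C@@H](B2OC(C)(C)C(C)(C)O2)[C@H](CC(=O)OC)[C@H](O[Si](C)(C)C(C)(C)C)C1 | intermediate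
16 | methyl 2-[(1S,2S,3R,6R)-6-(TBSO)-2-hydroxy-4-oxo-3-(prop-1-en-2-yl)cyclohexyl]acetate | O=C1[C@H](C(C)=C)[C@@H](O)[C@H](CC(=O)OC)[C@H](O[Si](C)(C)C(C)(C)C)C1 | intermediate
17 | methyl 2-[(1S,2S,3R,4R,6R)-6-(TBSO)-4-ethenyl-2,4-dihydroxy-3-(prop-1-en-2-yl)cyclohexyl]acetate | O[C@]1(C=C)[C@H](C(C)=C)[C@@H](O)[C@H](CC(=O)OC)[C@H](O[Si](C)(C)C(C)(C)C)C1 | intermediate
18 | (3aS,4R,6R,7R,7aS)-4-(TBSO)-6-ethenyl-6-hydroxy-7-(prop-1-en-2-yl)hexahydro-1-benzofuran-2(3H)-one (trans-fused lactone, vinyl trans to isopropenyl) | O[C@]1(C=C)[C@H](C(C)=C)[C@H]2OC(=O)C[C@@H]2[C@H](O[Si](C)(C)C(C)(C)C)C1 | intermediate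
19 | potassium enolate of 8β-(TBSO)-10-oxo-13,14-dinorgermacr-4-en-6α,12-olide (enolate C10=C1, C2 and C9 trans, 4E) | CC(C)(C)[Si](C)(C)O[C@@H]1C/C([O-])=C/CC/C(C)=C/[C@H]2OC(=O)C[C@@H]21.[K+] | intermediate
20 | 8β-(TBSO)-10-(trifluoromethanesulfonyloxy)-13,14-dinorgermacra-1(10),4-dien-6α,12-olide (4E; C2 and C9 trans across C1=C10) | CC(C)(C)[Si](C)(C)O[C@@H]1C/C(OS(=O)(=O)C(F)(F)F)=C/CC/C(C)=C/[C@H]2OC(=O)C[C@@H]21 | intermediate
21 | 8β-(TBSO)-14-hydroxy-13-norgermacra-1(10),4-dien-6α,12-olide | CC(C)(C)[Si](C)(C)O[C@@H]1C/C(CO)=C/CC/C(C)=C/[C@H]2OC(=O)C[C@@H]21 | intermediate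
22 | 13-(dimethylamino)-8β-(TBSO)-14-hydroxygermacra-1(10),4-dien-6α,12-olide (C11 epimers) | CC(C)(C)[Si](C)(C)O[C@@H]1C/C(CO)=C/CC/C(C)=C/[C@H]2OC(=O)C(CN(C)C)[C@@H]21 | intermediate
23 | 13-(trimethylammonio)-8β-(TBSO)-14-hydroxygermacra-1(10),4-dien-6α,12-olide iodide (C11 epimers) | CC(C)(C)[Si](C)(C)O[C@@H]1C/C(CO)=C/CC/C(C)=C/[C@H]2OC(=O)C(C[N+](C)(C)C)[C@@H]21.[I-] | intermediate
24 | 8β-(TBSO)-14-hydroxygermacra-1(10),4,11(13)-trien-6α,12-olide | CC(C)(C)[Si](C)(C)O[C@@H]1C/C(CO)=C/CC/C(C)=C/[C@H]2OC(=O)C(=C)[C@@H]21 | intermediate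
25 | 1β,10α-epoxy-8β-(TBSO)-14-hydroxygermacra-4,11(13)-dien-6α,12-olide | CC(C)(C)[Si](C)(C)O[C@@H]1C[C@@]2(CO)O[C@@H]2CC/C(C)=C/[C@H]2OC(=O)C(=C)[C@@H]21 | intermediate
26 | 14-acetoxy-1β,10α-epoxy-8β-(TBSO)germacra-4,11(13)-dien-6α,12-olide | CC(C)(C)[Si](C)(C)O[C@@H]1C[C@@]2(COC(C)=O)O[C@@H]2CC/C(C)=C/[C@H]2OC(=O)C(=C)[C@@H]21 | intermediate
27 | 14-acetoxy-1β,10α-epoxy-8β-hydroxygermacra-4,11(13)-dien-6α,12-olide | O[C@@H]1C[C@@]2(COC(C)=O)O[C@@H]2CC/C(C)=C/[C@H]2OC(=O)C(=C)[C@@H]21 | intermediate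
28 | 14-acetoxy-1β,10α-epoxy-8β-(methacryloyloxy)germacra-4,11(13)-dien-6α,12-olide (4E; CNP0150481.3) | C=C(C)C(=O)O[C@@H]1C[C@@]2(COC(C)=O)O[C@@H]2CC/C(C)=C/[C@H]2OC(=O)C(=C)[C@@H]21 | target

## Step count and risks

Total steps: 18. Longest linear sequence: 18 (fully linear from benzene).

Steps most likely to fail:

Step 6. The allyl radical at C10 sits next to the epoxide and could be oxidised at its other terminus (C6) or open the epoxide. The fallback sets out from 9: SeO2 (0.5 equiv) and t-BuOOH in CH2Cl2 at 23 °C, an ene/[2,3]-sigmatropic hydroxylation that cannot transpose the alkene, give the allylic alcohol methyl 2-[(1S,2S,6R)-5-hydroxy-7-oxabicyclo[4.1.0]hept-3-en-2-yl]acetate F1. Dess–Martin periodinane then oxidises it to the enone, and the route is rejoined at 10.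

Step 11. Conjugate borylation of the hindered cross-conjugated dienone may be slow, and oxidation of the boronate can trigger dehydration of the aldol. The fallback sets out from 14: t-BuOOH and DBU in CH2Cl2 (Weitz–Scheffer epoxidation, anti to the C7 and C8 substituents) give the epoxy ketone methyl 2-[4-(TBSO)-2-oxo-1-(prop-1-en-2-yl)-7-oxabicyclo[4.1.0]hept-5-yl]acetate F2. SmI2 in THF/MeOH at −90 °C then cleaves the C5–O bond and protonation at C5 gives the trans aldol, so the route is rejoined at 16.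

Step 13. The lactone may be enolised or attacked under the basic rearrangement conditions before the enolate is trapped. The fallback sets out from 18 and masks the carbonyl: i-Bu2AlH in CH2Cl2 at −78 °C gives the lactol of 18 F3, and MeOH with pyridinium p-toluenesulfonate gives the methyl acetal of 18 F4, which has neither an electrophilic carbonyl nor an acidic C–H. The same KN(SiMe3)2/18-crown-6 rearrangement and PhNTf2 trapping then give the enol triflate methyl acetal F5, and AcOH/THF/H2O frees the enol triflate lactol F6. PhI(OAc)2 with catalytic 2,2,6,6-tetramethylpiperidin-1-oxyl in CH2Cl2 oxidises it to the lactone, and the route is rejoined at 20.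

## Further compounds

F1 | step 6 | methyl 2-[(1S,2S,6R)-5-hydroxy-7-oxabicyclo[4.1.0]hept-3-en-2-yl]acetate (carbinol epimers) | OC1C=C[C@H](CC(=O)OC)[C@@H]2O[C@@H]21
F2 | step 11 | methyl 2-[4-(TBSO)-2-oxo-1-(prop-1-en-2-yl)-7-oxabicyclo[4.1.0]hept-5-yl]acetate (epoxide trans to the side chain and to the silyloxy group) | O=C1[C@@]2(C(C)=C)O[C@H]2[C@H](CC(=O)OC)[C@H](O[Si](C)(C)C(C)(C)C)C1
F3 | step 13 | lactol of 18 (2-hydroxy in place of 2-oxo; anomers) | O[C@]1(C=C)[C@H](C(C)=C)[C@H]2OC(O)C[C@@H]2[C@H](O[Si](C)(C)C(C)(C)C)C1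
F4 | step 13 | methyl acetal of 18 (2-methoxy in place of 2-oxo; anomers) | O[C@]1(C=C)[C@H](C(C)=C)[C@H]2OC(OC)C[C@@H]2[C@H](O[Si](C)(C)C(C)(C)C)C1
F5 | step 13 | 6α,12-epoxy-12-methoxy-8β-(TBSO)-10-(trifluoromethanesulfonyloxy)-13,14-dinorgermacra-1(10),4-diene (anomers) | CC(C)(C)[Si](C)(C)O[C@@H]1C/C(OS(=O)(=O)C(F)(F)F)=C/CC/C(C)=C/[C@H]2OC(OC)C[C@@H]21
F6 | step 13 | 6α,12-epoxy-12-hydroxy-8β-(TBSO)-10-(trifluoromethanesulfonyloxy)-13,14-dinorgermacra-1(10),4-diene (anomers) | CC(C)(C)[Si](C)(C)O[C@@H]1C/C(OS(=O)(=O)C(F)(F)F)=C/CC/C(C)=C/[C@H]2OC(O)C[C@@H]21
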